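(The earlier runs and the new flask are simulated with made-up constants; scatter was added.)

- In a one-step world each incoming ligand changes one starting complex, and the charge ratio of ligand to complex says where the flask stops. For epsilon, eta and theta that ratio is 0.900.
- Our decision is whether to run these flasks at this charge or to raise the ligand.

common to all: starting complex 0.050 M
- south-west: incoming ligand 0.022 M; temperature −20 °C; run made earlier
- epsilon: incoming ligand 0.0450 M; temperature −20 °C; time 30 min
- eta: incoming ligand 0.0450 M; temperature −12 °C; time 30 min
- theta: incoming ligand 0.0450 M; temperature −4 °C; time 30 min

south-west run (percent of the starting complex charged)

| time / min | complex with two exchanged / % | starting complex / % | complex with three exchanged / % | complex with one exchanged / % |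
|---|---|---|---|---|
| 0.417 | 0 | 96.4 | 0 | 1.4 |
| 1.00 | 0.5 | 94.4 | 0.6 | 5.7 |
| 2.00 | 0.7 | 92.9 | 0 | 8.2 |
| 3.00 | 2.0 | 90.1 | 1.7 | 10.2 |

(standard deviation of a reading: 1 percentage point)

- amounts and yields of leaving ligand count crystals too
- given per volume of solution although it is solid: crystals
- the numbers in the tables scatter by 1 percentage point (one standard deviation)
- steps that have been proposed: starting complex + incoming ligand -> leaving ligand + complex with one exchanged; complex with one exchanged + incoming ligand -> leaving ligand + complex with two exchanged; complex with two exchanged + incoming ligand -> leaving ligand + complex with three exchanged; crystals <-> leaving ligand
- the earlier runs do not show what temperature does; that part of a forecast is a guess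
- no earlier run changes the charge of incoming ligand; that part of a forecast is a guess

1. which of these there is most of at the end, counted by the starting complex in it, epsilon (complex with two exchanged / starting complex / complex with one exchanged / complex with three exchanged)
2. which of these there is most of at the end, counted by the starting complex in it, eta (complex with two exchanged / starting complex / complex with one exchanged / complex with three exchanged)
3. which of these there is most of at the end, counted by the starting complex in it, theta (complex with two exchanged / starting complex / complex with one exchanged / complex with three exchanged)
4. final amount of the leader among these, as a percentage of the starting complex charged, in epsilon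
5. final amount of the leader among these, as a percentage of the starting complex charged, in eta
6. final amount of the leader among these, as a percentage of the starting complex charged, in theta

- The proposed steps go on, though: a changed complex can take a further ligand.
- The last south-west reading, at 3.00 min, gives a ligand cost, the ligand spent per complex touched, with each form counted by its exchanges. It reads 1.39, which is more than one, and it carries the scatter.
- The reach, 0.648, is the charge ratio over the cost: the fraction of the charged complex that the ligand can touch before it is spent.
- The crossing is a reach of one. With the cost held, ligand is the limiting reagent below it, and the complex runs out first above it.
- Our reach is below one, so we reckon that 35.2% of the starting complex stays untouched.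
- Complex with one exchanged held 73.4% of the touched forms in that south-west reading. Our reckoning therefore gives it 47.6%, more than the starting complex left.
- The reach says where the ligand ends, not when. Holding the cost across temperature and charge is a guess.
- We keep the charge and run the flasks.
- The forecast differs from our reckoning. It names starting complex as leader in epsilon, starting complex in eta and starting complex in theta, at 50%, 46% and 45%: “It leads in all three runs.”
- The flasks give complex with one exchanged at 57.6% in epsilon, complex with one exchanged at 64.6% in eta, and complex with one exchanged at 68.0% in theta.

    starting complex + incoming ligand → leaving ligand + complex with one exchanged (k = 1.90 M⁻¹ min⁻¹, Ea = 59.0 kJ mol⁻¹)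
    complex with one exchanged + incoming ligand → leaving ligand + complex with two exchanged (k = 0.380 M⁻¹ min⁻¹, Ea = 45.0 kJ mol⁻¹)
    complex with two exchanged + incoming ligand → leaving ligand + complex with three exchanged (k = 5.00 M⁻¹ min⁻¹, Ea = 46.0 kJ mol⁻¹)
    crystals ⇌ leaving ligand, rate k4*(cs4 - [leaving ligand]) while solid is left; crystals form when [leaving ligand] > cs4 (solubility = 40.0 mM, k = 28.0 min⁻¹)
    (constants at −20 °C)

- In theta at 1.44 min, the step from starting complex uses ligand 12 times as fast as the step from complex with one exchanged. At the end of theta, 0.12% of the ligand remains and 76.6% of the complex is touched, more than our reach of 64.8%, which puts the cost there at 1.17.
- The neighbour flask is theta charged with 0.013 M of starting complex instead. Its charge ratio is 3.46, and our cost gives a reach of 2.49, above one, so the complex should run out first. It does: 0.054% of the starting complex and 39% of the ligand remain, and complex with three exchanged leads at 54.7%.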